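**Retrosynthetic overview**

1. The route rests on the fully substituted central benzene ring. Around it, carbon substituents (the diarylmethane CH2 and the C4 methylenes of the two pyran rings) alternate with oxygens (one free OH between the benzyl carbon and a pyran CH2, and the two pyran ring oxygens bound to the ketal carbons). It is cut into one aldoketene and two identical silyl ynol ethers, a formal (2+2+2) benzannulation.
2. Both cis-fused furo[2,3-b]pyran ketals are opened to γ-hydroxy methyl ketone arms, carried as dioxolane and TBS ether. They are closed last, on the two oxygens that the annulation delivers as silyl ethers, while the free OH is held as an allyl ether.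
3. Ketene source: a 3-arylpropanoyl chloride from 3-bromo-4-hydroxybenzaldehyde and isoprene (asymmetric heteroannulation makes the dihydrobenzofuran ring and its (S) centre), then a two-carbon homologation with Meldrum's acid.
4. Ynol ether: (R)-β-methyl-γ-butyrolactone, trans-propargylation (sets the second arm centre), Weinreb opening, methyl ketone, dioxolane, then acetylide oxidation and O-silylation.
5. Ring order: dihydrobenzofuran (step 1), central benzene (step 11), then both tetrahydrofuran and both pyran rings of the ketals (step 14).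

Key step: step 11

Remark on the chemistry: the ligand enantiomer in step 1 is assumed to be the one that gives (S)-C2, to be confirmed on aldehyde 3. The sp3 centres and alkene geometries of the transient species 19–23 are left undefined because aromatization erases them.

**Route**

Step 1
Reactants: 1 3-bromo-4-hydroxybenzaldehyde; 2 isoprene
Product: 3 (2S)-2-(prop-1-en-2-yl)-2,3-dihydro-1-benzofuran-5-carbaldehyde
Conditions: Pd2(dba)3·CHCl3 (cat.), chiral sulfinamide–phosphine ligand (TY-Phos type, cat.), NaOPh, CH2Cl2, 40 °C, sealed tube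
Reagents that add atoms: none
Why: Asymmetric Heck/Tsuji–Trost heteroannulation (Larock type), in which the aryl group adds to the CH2 terminus of the monosubstituted double bond of isoprene and the phenoxide closes the five-membered ring on the internal terminus of the π-allyl, the ligand controlling the face of C–O bond formation and so setting (S)-C2.

Step 2
Reactants: 3 (2S)-2-(prop-1-en-2-yl)-2,3-dihydro-1-benzofuran-5-carbaldehyde; 4 Meldrum's acid
Product: 5 5-{[(2S)-2-(prop-1-en-2-yl)-2,3-dihydro-1-benzofuran-5-yl]methyl}-2,2-dimethyl-1,3-dioxane-4,6-dione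
Conditions: Hantzsch ester, L-proline (cat.), EtOH, rt
Reagents that add atoms: none
Why: Tandem Knoevenagel condensation and transfer hydrogenation (reductive alkylation of Meldrum's acid), in which only the highly electrophilic arylidene double bond accepts hydride from the dihydropyridine and the isolated isopropenyl alkene is left alone.

Step 3
Reactants: 5 5-{[(2S)-2-(prop-1-en-2-yl)-2,3-dihydro-1-benzofuran-5-yl]methyl}-2,2-dimethyl-1,3-dioxane-4,6-dione
Product: 6 3-[(2S)-2-(prop-1-en-2-yl)-2,3-dihydro-1-benzofuran-5-yl]propanoic acid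
Conditions: pyridine/H2O (10:1), reflux
Reagents that add atoms: water, O
Why: Hydrolytic opening of the Meldrum's acid ring followed by decarboxylation of the malonic acid, under weakly basic conditions that do not touch the allylic aryl ether or the alkene.

Step 4
Reactants: 6 3-[(2S)-2-(prop-1-en-2-yl)-2,3-dihydro-1-benzofuran-5-yl]propanoic acid
Product: 7 3-[(2S)-2-(prop-1-en-2-yl)-2,3-dihydro-1-benzofuran-5-yl]propanoyl chloride
Conditions: Ghosez reagent, CH2Cl2, 0 °C to rt; used crude
Reagents that add atoms: 1-chloro-N,N,2-trimethylprop-1-en-1-amine, CC(C)=C(Cl)N(C)C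
Why: Acid chloride formation with an α-chloroenamine under neutral conditions, so that no HCl is released onto the isopropenyl group.

Step 5
Reactants: 8 (R)-4-methyldihydrofuran-2(3H)-one; 9 3-bromo-1-(trimethylsilyl)prop-1-yne
Product: 10 (3R,4R)-4-methyl-3-[3-(trimethylsilyl)prop-2-yn-1-yl]oxolan-2-one (trans)
Conditions: LDA, THF, −78 °C; then 9, DMPU, −78 to −40 °C
Reagents that add atoms: none
Why: Alkylation of the lactone lithium enolate, in which the propargylic bromide approaches anti to the neighbouring C4 methyl group (1,2-induction from the substrate) to give the trans lactone, which is also the more stable isomer.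

Step 6
Reactants: 10 (3R,4R)-4-methyl-3-[3-(trimethylsilyl)prop-2-yn-1-yl]oxolan-2-one
Product: 12 (2R,3R)-4-[(tert-butyldimethylsilyl)oxy]-N-methoxy-N,3-dimethyl-2-[3-(trimethylsilyl)prop-2-yn-1-yl]butanamide, via hydroxy Weinreb amide 11 (not isolated)
Conditions: MeNH(OMe)·HCl, AlMe3, CH2Cl2, 0 °C to rt; then TBSCl, imidazole, DMF, rt
Reagents that add atoms: N,O-dimethylhydroxylamine hydrochloride, CNOC.Cl; tert-butyldimethylsilyl chloride, CC(C)(C)[Si](C)(C)Cl
Why: Weinreb aminolysis of the lactone by the aluminium amide and immediate silylation of the freed primary alcohol to block relactonization, with no bond to either stereocentre broken.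

Step 7
Reactants: 12 (2R,3R)-4-[(tert-butyldimethylsilyl)oxy]-N-methoxy-N,3-dimethyl-2-[3-(trimethylsilyl)prop-2-yn-1-yl]butanamide
Product: 13 (3R,4R)-5-[(tert-butyldimethylsilyl)oxy]-4-methyl-3-[3-(trimethylsilyl)prop-2-yn-1-yl]pentan-2-one
Conditions: MeMgBr, THF, 0 °C
Reagents that add atoms: methylmagnesium bromide, C[Mg]Br
Why: Weinreb ketone synthesis, in which the chelated tetrahedral adduct survives until work-up, so that over-addition and epimerization of the α-centre are avoided.

Step 8
Reactants: 13 (3R,4R)-5-[(tert-butyldimethylsilyl)oxy]-4-methyl-3-[3-(trimethylsilyl)prop-2-yn-1-yl]pentan-2-one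
Product: 14 tert-butyl{[(2R,3R)-2-methyl-3-(2-methyl-1,3-dioxolan-2-yl)-6-(trimethylsilyl)hex-5-yn-1-yl]oxy}dimethylsilane
Conditions: (TMSOCH2)2, TMSOTf (cat.), CH2Cl2, −78 to −20 °C; pyridine quench
Reagents that add atoms: 1,2-bis(trimethylsilyloxy)ethane, C[Si](C)(C)OCCO[Si](C)(C)C
Why: Noyori ketalization under aprotic low-temperature conditions, which masks the ketone without enolizing the α-branched centre and leaves the TBS ether and the alkynylsilane in place.

Step 9
Reactants: 14 tert-butyl{[(2R,3R)-2-methyl-3-(2-methyl-1,3-dioxolan-2-yl)-6-(trimethylsilyl)hex-5-yn-1-yl]oxy}dimethylsilane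
Product: 15 tert-butyl{[(2R,3R)-2-methyl-3-(2-methyl-1,3-dioxolan-2-yl)hex-5-yn-1-yl]oxy}dimethylsilane
Conditions: K2CO3 (cat.), MeOH, rt
Reagents that add atoms: none
Why: Base-catalysed methanolysis of the alkynyl C–Si bond, to which the alkyl TBS ether and the dioxolane are inert.

Step 10
Reactants: 15 tert-butyl{[(2R,3R)-2-methyl-3-(2-methyl-1,3-dioxolan-2-yl)hex-5-yn-1-yl]oxy}dimethylsilane
Product: 17 triisopropyl{[(4R,5R)-6-[(tert-butyldimethylsilyl)oxy]-5-methyl-4-(2-methyl-1,3-dioxolan-2-yl)hex-1-yn-1-yl]oxy}silane, via lithium ynolate 16 (not isolated)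
Conditions: n-BuLi, THF, −78 °C; t-BuOOLi (from t-BuOOH and LiHMDS), −78 to 0 °C; TIPSOTf, −78 °C
Reagents that add atoms: tert-butyl hydroperoxide, CC(C)(C)OO; triisopropylsilyl trifluoromethanesulfonate, CC(C)[Si](OS(=O)(=O)C(F)(F)F)(C(C)C)C(C)C
Why: Oxygen transfer from lithium tert-butyl peroxide to the lithium acetylide (Julia-type ynolate synthesis) and O-silylation of the ynolate by the bulky silyl triflate, which should give the silyl ynol ether and not the silylketene.

Step 11
Reactants: 7 3-[(2S)-2-(prop-1-en-2-yl)-2,3-dihydro-1-benzofuran-5-yl]propanoyl chloride; 17 silyl ynol ether (2 equivalents)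
Product: 24 2-{[(2S)-2-(prop-1-en-2-yl)-2,3-dihydro-1-benzofuran-5-yl]methyl}-3,5-bis(triisopropylsilyloxy)-4,6-bis[(2R,3R)-4-(tert-butyldimethylsilyloxy)-3-methyl-2-(2-methyl-1,3-dioxolan-2-yl)butyl]phenol, via aldoketene 18 (not isolated), via silyloxycyclobutenone 19 (not isolated), via vinylketene 20 (not isolated), via vinylcyclobutenone 21 (not isolated), via dienylketene 22 (not isolated), via cyclohexadienone 23 (not isolated)
Conditions: Et3N, toluene, rt, slow addition of 7 to 17; filtration under Ar; then 80 to 110 °C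
Reagents that add atoms: none
Why: Proposed new method: Et3N dehydrochlorinates 7 to aldoketene 18, whose carbonyl carbon is attacked by the oxygen-free (nucleophilic) alkyne carbon of 17 to give by [2+2] addition the 4-benzyl-3-silyloxycyclobutenone 19; after the ammonium salt is removed, heating opens 19 (4π electrocyclic) to vinylketene 20, which adds a second 17 in the same sense to give 21, and 21 opens to dienylketene 22, closes (6π electrocyclic) to dienone 23 and tautomerizes to 24. The closest known reactions are the [2+2] addition of ketenes to silyl ynol ethers giving 3-silyloxycyclobutenones and the Danheiser benzannulation of cyclobutenones with siloxyalkynes; not yet shown is an aldoketene-derived 3-silyloxycyclobutenone as the vinylketene source with the same alkyne serving both stages in one flask. The benzene ring is the only ring closed, by thermal disrotatory 6π electrocyclization of 22 joining the ketene carbon to the benzyl-bearing terminus, after the two cycloadditions have made the three new ring C–C bonds (benzyl carbon to silyloxy carbon, hydroxyl carbon to an arm-bearing carbon, central silyloxy carbon to the other arm-bearing carbon). No stereocentre is created in 24: the sp3 centres of 19, 21 and 23 vanish on aromatization, and the four side-chain centres carry no enolizable carbonyl under the neutral thermal conditions. The step needs only regioselectivity, which the polarity of the ynol ether secures in both cycloadditions (the oxygen-bearing alkyne carbon bonds to the ketene α-carbon), so that C and O substituents alternate and the former ketene oxygen becomes the one free hydroxyl next to the benzyl group; filtering off the base before heating suppresses the C4–H to C2 proton shift in 19 that would exchange benzyl and arm.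

Step 12
Reactants: 24 hexasubstituted phenol
Product: 25 allyl ether of 24 (2-allyloxy-1-benzyl-type arene with both aryl TIPS ethers, both TBS ethers and both dioxolanes intact)
Conditions: NaH, allyl bromide, THF/DMF, 0 °C to rt
Reagents that add atoms: allyl bromide, C=CCBr
Why: Williamson etherification of the single free phenol, while the di-ortho-substituted aryl TIPS ethers are too hindered to be cleaved and sit meta to the phenoxide, so that no silyl migration is possible.

Step 13
Reactants: 25 allyl ether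
Product: 26 allyl-protected tetrol (two free phenols, two primary alcohols, two dioxolanes)
Conditions: TBAF, THF, 0 °C to rt, under Ar
Reagents that add atoms: none
Why: Fluoride-mediated cleavage of both aryl TIPS ethers and both alkyl TBS ethers, to which the allyl ether, the dioxolanes and the alkene are inert.

Step 14
Reactants: 26 allyl-protected tetrol
Product: 27 allyl ether of the target (both bicyclic ketals closed)
Conditions: CSA (cat.), CH2Cl2, 0 °C to rt
Reagents that add atoms: none
Why: Acid-catalysed intramolecular transketalization, in which each dioxolane opens to an oxocarbenium ion that is taken up by the primary alcohol (tetrahydrofuran ring) and, after loss of ethylene glycol, by the neighbouring phenol (pyran ring); each ketal centre is set under thermodynamic control by the adjacent ring-fusion CH because only the cis-fused bicycle is unstrained, and with the third oxygen allylated the reversible exchange can end in only one bis-ketal constitution.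

Step 15
Reactants: 27 allyl ether of the target
Product: 28 target CNP0131395.1 (free phenol; each bicyclic ketal R at the ketal carbon, at the ring-fusion CH and at the methyl-bearing carbon; (S) at the dihydrobenzofuran C2)
Conditions: Pd(PPh3)4 (cat.), morpholine, THF, rt
Reagents that add atoms: none
Why: Tsuji–Trost deallylation with an amine scavenger, in which the unhindered O-allyl group should ionize far faster than the α-branched, 1,1-disubstituted allylic ether of the dihydrobenzofuran (itself formed under Pd(0) in step 1), under neutral conditions that cannot scramble the ketals next to the freed phenol.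

**Compound list**

1 | 3-bromo-4-hydroxybenzaldehyde | O=Cc1ccc(O)c(Br)c1 | starting material
2 | isoprene | C=CC(C)=C | starting material
3 | (2S)-2-(prop-1-en-2-yl)-2,3-dihydro-1-benzofuran-5-carbaldehyde | C=C(C)[C@@H]1Cc2cc(C=O)ccc2O1 | intermediate
4 | Meldrum's acid (2,2-dimethyl-1,3-dioxane-4,6-dione) | CC1(C)OC(=O)CC(=O)O1 | starting material
5 | 5-{[(2S)-2-(prop-1-en-2-yl)-2,3-dihydro-1-benzofuran-5-yl]methyl}-2,2-dimethyl-1,3-dioxane-4,6-dione | C=C(C)[C@@H]1Cc2cc(CC3C(=O)OC(C)(C)OC3=O)ccc2O1 | intermediate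
6 | 3-[(2S)-2-(prop-1-en-2-yl)-2,3-dihydro-1-benzofuran-5-yl]propanoic acid | C=C(C)[C@@H]1Cc2cc(CCC(=O)O)ccc2O1 | intermediate
7 | 3-[(2S)-2-(prop-1-en-2-yl)-2,3-dihydro-1-benzofuran-5-yl]propanoyl chloride | C=C(C)[C@@H]1Cc2cc(CCC(=O)Cl)ccc2O1 | intermediate
8 | (R)-4-methyldihydrofuran-2(3H)-one | O=C1C[C@@H](C)CO1 | starting material
9 | 3-bromo-1-(trimethylsilyl)prop-1-yne | C[Si](C)(C)C#CCBr | starting material
10 | (3R,4R)-4-methyl-3-[3-(trimethylsilyl)prop-2-yn-1-yl]oxolan-2-one | C[Si](C)(C)C#CC[C@@H]1[C@@H](C)COC1=O | intermediate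
11 | (2R,3R)-4-hydroxy-N-methoxy-N,3-dimethyl-2-[3-(trimethylsilyl)prop-2-yn-1-yl]butanamide | CON(C)C(=O)[C@H](CC#C[Si](C)(C)C)[C@@H](C)CO | intermediate
12 | (2R,3R)-4-[(tert-butyldimethylsilyl)oxy]-N-methoxy-N,3-dimethyl-2-[3-(trimethylsilyl)prop-2-yn-1-yl]butanamide | CON(C)C(=O)[C@H](CC#C[Si](C)(C)C)[C@@H](C)CO[Si](C)(C)C(C)(C)C | intermediate
13 | (3R,4R)-5-[(tert-butyldimethylsilyl)oxy]-4-methyl-3-[3-(trimethylsilyl)prop-2-yn-1-yl]pentan-2-one | CC(=O)[C@H](CC#C[Si](C)(C)C)[C@@H](C)CO[Si](C)(C)C(C)(C)C | intermediate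
14 | tert-butyl{[(2R,3R)-2-methyl-3-(2-methyl-1,3-dioxolan-2-yl)-6-(trimethylsilyl)hex-5-yn-1-yl]oxy}dimethylsilane | CC1(OCCO1)[C@H](CC#C[Si](C)(C)C)[C@@H](C)CO[Si](C)(C)C(C)(C)C | intermediate
15 | tert-butyl{[(2R,3R)-2-methyl-3-(2-methyl-1,3-dioxolan-2-yl)hex-5-yn-1-yl]oxy}dimethylsilane | CC1(OCCO1)[C@H](CC#C)[C@@H](C)CO[Si](C)(C)C(C)(C)C | intermediate
16 | lithium ynolate of the arm (lithium (4R,5R)-6-(TBS-oxy)-5-methyl-4-(2-methyl-1,3-dioxolan-2-yl)hex-1-yn-1-olate) | [Li+].[O-]C#CC[C@@H](C1(C)OCCO1)[C@@H](C)CO[Si](C)(C)C(C)(C)C | intermediate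
17 | triisopropyl{[(4R,5R)-6-[(tert-butyldimethylsilyl)oxy]-5-methyl-4-(2-methyl-1,3-dioxolan-2-yl)hex-1-yn-1-yl]oxy}silane | CC(C)[Si](OC#CC[C@@H](C1(C)OCCO1)[C@@H](C)CO[Si](C)(C)C(C)(C)C)(C(C)C)C(C)C | intermediate
18 | aldoketene: 3-[(2S)-2-(prop-1-en-2-yl)-2,3-dihydro-1-benzofuran-5-yl]prop-1-en-1-one | C=C(C)[C@@H]1Cc2cc(CC=C=O)ccc2O1 | intermediate
19 | 4-(arylmethyl)-2-arm-3-(triisopropylsilyloxy)cyclobut-2-en-1-one (C4 undefined) | C=C(C)[C@@H]1Cc2cc(CC3C(=O)C(C[C@@H](C4(C)OCCO4)[C@@H](C)CO[Si](C)(C)C(C)(C)C)=C3O[Si](C(C)C)(C(C)C)C(C)C)ccc2O1 | intermediate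
20 | vinylketene: 2-arm-3-(triisopropylsilyloxy)-5-arylpenta-1,3-dien-1-one (alkene geometry undefined) | C=C(C)[C@@H]1Cc2cc(CC=C(O[Si](C(C)C)(C(C)C)C(C)C)C(C[C@@H](C3(C)OCCO3)[C@@H](C)CO[Si](C)(C)C(C)(C)C)=C=O)ccc2O1 | intermediate
21 | 4-vinylcyclobutenone: 2,4-bis-arm-3-(triisopropylsilyloxy)-4-[1-(triisopropylsilyloxy)-3-arylprop-1-enyl]cyclobut-2-en-1-one (C4 and alkene undefined) | C=C(C)[C@@H]1Cc2cc(CC=C(O[Si](C(C)C)(C(C)C)C(C)C)C3(C[C@@H](C4(C)OCCO4)[C@@H](C)CO[Si](C)(C)C(C)(C)C)C(=O)C(C[C@@H](C4(C)OCCO4)[C@@H](C)CO[Si](C)(C)C(C)(C)C)=C3O[Si](C(C)C)(C(C)C)C(C)C)ccc2O1 | intermediate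
22 | dienylketene: 2,4-bis-arm-3,5-bis(triisopropylsilyloxy)-7-arylhepta-1,3,5-trien-1-one (alkene geometries undefined) | C=C(C)[C@@H]1Cc2cc(CC=C(O[Si](C(C)C)(C(C)C)C(C)C)C(C[C@@H](C3(C)OCCO3)[C@@H](C)CO[Si](C)(C)C(C)(C)C)=C(O[Si](C(C)C)(C(C)C)C(C)C)C(C[C@@H](C3(C)OCCO3)[C@@H](C)CO[Si](C)(C)C(C)(C)C)=C=O)ccc2O1 | intermediate
23 | 6-(arylmethyl)-2,4-bis-arm-3,5-bis(triisopropylsilyloxy)cyclohexa-2,4-dien-1-one (C6 undefined) | C=C(C)[C@@H]1Cc2cc(CC3C(=O)C(C[C@@H](C4(C)OCCO4)[C@@H](C)CO[Si](C)(C)C(C)(C)C)=C(O[Si](C(C)C)(C(C)C)C(C)C)C(C[C@@H](C4(C)OCCO4)[C@@H](C)CO[Si](C)(C)C(C)(C)C)=C3O[Si](C(C)C)(C(C)C)C(C)C)ccc2O1 | intermediate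
24 | 2-{[(2S)-2-(prop-1-en-2-yl)-2,3-dihydro-1-benzofuran-5-yl]methyl}-3,5-bis(triisopropylsilyloxy)-4,6-bis[(2R,3R)-4-(tert-butyldimethylsilyloxy)-3-methyl-2-(2-methyl-1,3-dioxolan-2-yl)butyl]phenol | C=C(C)[C@@H]1Cc2cc(Cc3c(O)c(C[C@@H](C4(C)OCCO4)[C@@H](C)CO[Si](C)(C)C(C)(C)C)c(O[Si](C(C)C)(C(C)C)C(C)C)c(C[C@@H](C4(C)OCCO4)[C@@H](C)CO[Si](C)(C)C(C)(C)C)c3O[Si](C(C)C)(C(C)C)C(C)C)ccc2O1 | intermediate
25 | allyl ether of 24 | C=C(C)[C@@H]1Cc2cc(Cc3c(OCC=C)c(C[C@@H](C4(C)OCCO4)[C@@H](C)CO[Si](C)(C)C(C)(C)C)c(O[Si](C(C)C)(C(C)C)C(C)C)c(C[C@@H](C4(C)OCCO4)[C@@H](C)CO[Si](C)(C)C(C)(C)C)c3O[Si](C(C)C)(C(C)C)C(C)C)ccc2O1 | intermediate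
26 | allyl-protected tetrol: 4-allyloxy-5-(arylmethyl)-2,6-bis[(2R,3R)-4-hydroxy-3-methyl-2-(2-methyl-1,3-dioxolan-2-yl)butyl]benzene-1,3-diol | C=C(C)[C@@H]1Cc2cc(Cc3c(OCC=C)c(C[C@@H](C4(C)OCCO4)[C@@H](C)CO)c(O)c(C[C@@H](C4(C)OCCO4)[C@@H](C)CO)c3O)ccc2O1 | intermediate
27 | allyl ether of the target (both cis-fused bicyclic ketals closed) | C=C(C)[C@@H]1Cc2cc(Cc3c(OCC=C)c4c(c5c3O[C@@]3(C)OC[C@H](C)[C@H]3C5)O[C@@]3(C)OC[C@H](C)[C@H]3C4)ccc2O1 | intermediate
28 | CNP0131395.1 | C=C(C)[C@@H]1Cc2cc(Cc3c(O)c4c(c5c3O[C@@]3(C)OC[C@H](C)[C@H]3C5)O[C@@]3(C)OC[C@H](C)[C@H]3C4)ccc2O1 | target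

**Step count and risks**

Total: 15 steps. Longest linear sequence: 11 steps (steps 5–15, from lactone 8); the aryl branch joins after 4 steps.

Steps most likely to fail:

1. Step 11 (carries the label). The aldoketene may dimerize or be acylated faster than it is trapped. A base-induced proton shift in 19 may scramble the C/O pattern. The donor-substituted cyclobutenone may open too slowly, so that the ynol ether decomposes first. Fallback, all by known reaction types: it sets out from siloxyalkyne 17 and aldehyde 3 and comes back at 27. Ketene gas (CH2=C=O, CH2Cl2, 0 °C) adds to 17 to give the 4-unsubstituted 2-alkyl-3-silyloxycyclobutenone F1, which is isolated and heated with a second equivalent of 17 (toluene, 80–110 °C, Danheiser benzannulation) to give the pentasubstituted phenol F2, which carries H where the benzyl group belongs. F2 is allylated as in step 12 to the allyl ether F3, desilylated as in step 13 to the tetrol F4 and closed as in step 14 to the allyl-protected bis-ketal F5, which has one free ring CH between the allyloxy carbon and a ketal oxygen. Aldehyde 3 is reduced (NaBH4, MeOH, 0 °C) to the benzylic alcohol F6. Friedel–Crafts benzylation of F5 with F6 (Sc(OTf)3 cat., CH2Cl2, 0 °C) at the only unsubstituted, triply oxygen-activated ring carbon should give 27, and step 15 follows.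

2. Step 10. Oxygen transfer to the acetylide may be incomplete, and C-silylation or hydrolysis of the ynol ether during work-up may compete. Fallback: it sets out from alkyne 15 and comes back at ynolate 16 and so at 17. Oxidative cleavage of the terminal alkyne (RuCl3 cat., NaIO4, NaHCO3-buffered CCl4/MeCN/H2O) gives the nor-acid F7, and TMSCHN2 (toluene/MeOH) gives the methyl ester F8. Kowalski ester homologation (LiCHBr2 from CH2Br2 and LiTMP, THF, −78 °C; then n-BuLi, −78 to 0 °C) rearranges F8 to the same lithium ynolate 16, which is silylated on oxygen as in the main route.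

3. Step 14. The acid may isomerize the isopropenyl-dihydrobenzofuran, or intermolecular ketal exchange may occur before both bicycles have closed. Fallback with a staged closure: it sets out from 25 and comes back at 27. PPTS in MeOH (40 °C) removes both TBS groups and exchanges each dioxolane for the five-membered cyclic methyl ketal while the phenols are still silylated, giving the bis(2-methoxy-2-methyltetrahydrofuran) F9 as an anomeric mixture. TBAF then frees the two phenols to give the diphenol F10. Loss of methanol under PPTS (cat.) in benzene with 4 Å molecular sieves at 50 °C closes the two pyran rings and converges the anomers on 27.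

**Further compounds**

F1 | step 11 | 2-[(2R,3R)-4-(TBS-oxy)-3-methyl-2-(2-methyl-1,3-dioxolan-2-yl)butyl]-3-(triisopropylsilyloxy)cyclobut-2-en-1-one | O=C1CC(O[Si](C(C)C)(C(C)C)C(C)C)=C1C[C@@H](C2(C)OCCO2)[C@@H](C)CO[Si](C)(C)C(C)(C)C
F2 | step 11 | 3,5-bis(triisopropylsilyloxy)-2,4-bis[(2R,3R)-4-(TBS-oxy)-3-methyl-2-(2-methyl-1,3-dioxolan-2-yl)butyl]phenol | Oc1cc(O[Si](C(C)C)(C(C)C)C(C)C)c(C[C@@H](C2(C)OCCO2)[C@@H](C)CO[Si](C)(C)C(C)(C)C)c(O[Si](C(C)C)(C(C)C)C(C)C)c1C[C@@H](C2(C)OCCO2)[C@@H](C)CO[Si](C)(C)C(C)(C)C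
F3 | step 11 | allyl ether of F2 | C=CCOc1cc(O[Si](C(C)C)(C(C)C)C(C)C)c(C[C@@H](C2(C)OCCO2)[C@@H](C)CO[Si](C)(C)C(C)(C)C)c(O[Si](C(C)C)(C(C)C)C(C)C)c1C[C@@H](C2(C)OCCO2)[C@@H](C)CO[Si](C)(C)C(C)(C)C
F4 | step 11 | 4-allyloxy-2,6-bis[(2R,3R)-4-hydroxy-3-methyl-2-(2-methyl-1,3-dioxolan-2-yl)butyl]benzene-1,3-diol | C=CCOc1cc(O)c(C[C@@H](C2(C)OCCO2)[C@@H](C)CO)c(O)c1C[C@@H](C2(C)OCCO2)[C@@H](C)CO
F5 | step 11 | allyl-protected bis-ketal lacking the benzyl group (one free ring CH) | c1c(OCC=C)c2c(c3c1O[C@@]1(C)OC[C@H](C)[C@H]1C3)O[C@@]1(C)OC[C@H](C)[C@H]1C2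
F6 | step 11 | [(2S)-2-(prop-1-en-2-yl)-2,3-dihydro-1-benzofuran-5-yl]methanol | C=C(C)[C@@H]1Cc2cc(CO)ccc2O1
F7 | step 10 | (3R,4R)-5-(TBS-oxy)-4-methyl-3-(2-methyl-1,3-dioxolan-2-yl)pentanoic acid | OC(=O)C[C@@H](C1(C)OCCO1)[C@@H](C)CO[Si](C)(C)C(C)(C)C
F8 | step 10 | methyl (3R,4R)-5-(TBS-oxy)-4-methyl-3-(2-methyl-1,3-dioxolan-2-yl)pentanoate | COC(=O)C[C@@H](C1(C)OCCO1)[C@@H](C)CO[Si](C)(C)C(C)(C)C
F9 | step 14 | allyl ether with both arms as 2-methoxy-2-methyltetrahydrofurans and both aryl TIPS ethers (anomeric centres undefined) | C=C(C)[C@@H]1Cc2cc(Cc3c(OCC=C)c(C[C@H]4C(C)(OC)OC[C@@H]4C)c(O[Si](C(C)C)(C(C)C)C(C)C)c(C[C@H]4C(C)(OC)OC[C@@H]4C)c3O[Si](C(C)C)(C(C)C)C(C)C)ccc2O1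
F10 | step 14 | diphenol from F9 (anomeric centres undefined) | C=C(C)[C@@H]1Cc2cc(Cc3c(OCC=C)c(C[C@H]4C(C)(OC)OC[C@@H]4C)c(O)c(C[C@H]4C(C)(OC)OC[C@@H]4C)c3O)ccc2O1
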